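Numbering used throughout: 1 auxiliary, 2 acid chloride, 3 imide, 4 enolate, 5 dimer, 6 diallyl diol, 7 dibenzyl ether diene, 8 bis(ozonide), 9 dialdehyde, 10 phosphonium salt, 11 methoxyacetyl chloride, 12 methylene ylide, 13 acylphosphonium salt, 14 keto ylide, 15 bis(enone), 16 dimethyl malonate, 17 bis-Michael adduct, 18 bis(dione ester), 19 bis(keto acid), 20 bis(dione), 21 bis(phenol), 22 bis(trimethoxyarene) dibenzyl ether, 23 diol, 24 hydroxy aldehyde, 25 lactol, 26 target.

## Analysis of the target

(-)-Cubebininolide 26 is a γ-butyrolactone (numbered here O1, C1 carbonyl, C2, C3, C4) with a 3,4,5-trimethoxybenzyl group on the α carbon C2 (through C7') and an identical one on the β carbon C3 (through C7''). C2 and C3 are the only stereocentres; both are R and the two benzyl groups are trans. Apart from the oxidation level of C1 the molecule is C2-symmetric: reducing C1 to CH2OH gives a diol with a twofold axis through the C2–C3 bond. C2 sits next to the lactone carbonyl and can epimerise under base, the lactone opens with alkoxide or hydroxide, and the electron-rich arenes are sensitive to oxidants and electrophiles. Any cationic chemistry at C7' or C7'' is dangerous, because such cations close onto the other arene to give aryltetralins. The difficulty is therefore the absolute configuration of two adjacent CH centres with nearly identical substituents, combined with installing two densely oxygenated arenes without disturbing them. The plan rests on one feature: each aryl ring has a single carbon substituent (C7' or C7''), para to the central methoxy group and meta to the outer two. That is the pattern of C5 in a 2-methoxycyclohexane-1,3-dione, whose two carbonyl oxygens and C2 methoxy group become the three contiguous aryl ethers on dehydrogenation.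

## Retrosynthetic reasoning

26 to 23. The C1 carbonyl is taken back to a CH2OH group, which gives the C2-symmetric diol 23. Either hydroxyl of 23 leads to the same lactone, so no differentiation is needed. This places the only base-labile arrangement (C2 next to a carbonyl) in the very last step.

23 to 22. The two hydroxyls are masked as benzyl ethers. The mask has to survive alkoxide at reflux, hot aqueous hydroxide, warm mineral acid and a halogen oxidant in a hot alcohol; silyl ethers would fail the last two. Benzyl ethers leave by hydrogenolysis, which the finished arenes tolerate.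

22 to 21 to 20. The aryl methyl ether bonds and the ring unsaturation are removed. Each arene becomes a six-membered dione ring with a methoxy group between the carbonyls, as in 20. The forward reaction is a two-electron oxidation per ring followed by completion of O-methylation, and it erases every ring stereocentre.

20 to 18. An ester group is put back on the ring carbon next to the side-chain-bearing carbon. This reveals the malonate origin of two ring carbons; the forward step is saponification and decarboxylation.

18 to 15 and 16 (key disconnection). Two bonds are cut in each ring. The first joins the ring carbon carrying the side chain to the ester-bearing carbon (conjugate addition). The second joins the methoxy-bearing carbon to the neighbouring carbonyl carbon that came from 16 (Claisen condensation). This is the best place to cut because it leaves an enone and a malonate, fixes the position of the side chain on the ring by construction, and keeps C2 and C3 one CH2 away from all carbonyl chemistry. The forward reaction must add 16 to both enones of 15 before ring closure and must avoid reactions between the two arms.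

15 to 9 and 14. The enone C=C bonds are cut as Wittig olefinations of dialdehyde 9 with the stabilised ylide 14. Cross-metathesis on the terminal alkenes of 7 is not used, because 7 is a 1,7-diene and a metathesis catalyst would close it to a six-membered cycloalkene faster than any cross-coupling. Olefination with a neutral ylide gives the E-enones and spares the 1,6-dialdehyde from intramolecular aldol condensation.

14 to 10 and 11. The keto ylide is made by C-acylation of the methylene ylide derived from 10 with acid chloride 11, in one step.

9 to 7 to 6. The aldehydes come from oxidative cleavage of the two vinyl groups of 7, which is the dibenzyl ether of diol 6.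

6 to 5 to 3, then 1 and 2. The C2–C3 bond is cut last. Dimer 5 is two molecules of imide 3 joined at their α carbons, so one oxidative enolate coupling forms the central bond and both stereocentres under control of the auxiliary 1. Reduction then removes the auxiliary and takes both centres out of enolisable positions for the whole middle of the route. Imide 3 comes from 1 and 2.

## Alternatives that were turned down

Alternative 1: The disconnection is at the two C7–aryl bonds. Both benzylic carbons start as the methyl groups of (2R,3R)-2,3-dimethyl-N1,N4-di(quinolin-8-yl)succinamide A1. 5-Iodo-1,2,3-trimethoxybenzene A2 is coupled twice by directed methyl C–H activation with Pd(OAc)2 A3 and AgOAc A4 to give the dibenzylsuccinamide A5. Removal of the amides and reduction would lead to diol 23.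
- For: it is the shortest plan (about half the step count), both arenes are bought complete, and the C2 symmetry is used fully. On step economy and convergence it is clearly stronger than the chosen route.
- Against: C2 and C3 are α to amide carbonyls during a hot carboxylate-mediated palladium step and again during cleavage of two hindered secondary amides, so epimerisation to the meso series is a real risk. Each methyl must be arylated once only, yet the CH2Ar groups of A5 still carry C–H bonds activated by the same directing group. Two chelating amides on adjacent carbons can bind one palladium together or close to a succinimide. Enantiopure A1 itself needs a resolution or a synthesis.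
- In exchange the chosen route keeps both centres away from any carbonyl while the carbon–carbon bonds are made, lets the stereo-defining dimer 5 be purified as a diastereomer, and has no mono- versus di-arylation question.

Alternative 2: The disconnection is at the C3–C4 bond and the C1–O1 bond. The ketone enolate of (R)-2-(3,4,5-trimethoxybenzyl)-4-oxo-4-(3,4,5-trimethoxyphenyl)butanoic acid A6 adds to formaldehyde A7 at C3. The hydroxy acid lactonises to the β-aroyl lactone A8, base funnels C3 to trans, and the C7'' ketone is finally reduced to CH2.
- For: it is convergent and shorter than the chosen route, uses commercial trimethoxyphenyl building blocks, and needs only one stereocentre from asymmetric synthesis. On length it is stronger.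
- Against: in A8 both ring centres are enolisable, one next to the lactone carbonyl and one next to the aryl ketone. The equilibration that corrects C3 can also invert C2, and two successive inversions give the enantiomer, so the optical purity rests on a rate difference. A7 can add twice or the aldol can dehydrate to a methylene ketone. The last deoxygenation passes a benzylic alcohol or cation beside an electron-rich ring, the classical path to aryltetralins.
- In exchange the chosen route has both centres fixed and non-enolisable from step 3 to step 12 and never raises C7' or C7'' above the CH2 level.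

Alternative 3: The disconnection is at the C2–C7' and C3–C7'' bonds. Buta-1,3-diene A9 adds to bis[(1S,2R,5S)-2-isopropyl-5-methylcyclohexyl] fumarate A10 under Et2AlCl A11 to give the cyclohexene diester A12. The trans relationship comes from the alkene geometry and the absolute sense from the ester groups. Reduction, benzylation and alkene cleavage would give dialdehyde 9 itself; the arenes would then be added as aryl nucleophiles and the two benzylic hydroxyls removed.
- For: the cycloaddition is cheap, scalable and highly predictable. For setting C2 and C3 it is at least as strong as, and probably stronger than, the oxidative dimerisation of step 2. The arenes are commercial and the total length is similar.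
- Against: C7' and C7'' arrive as aldehydes, so two aryl additions and two benzylic deoxygenations follow. The deoxygenations run through benzylic cations flanked by a second electron-rich ring and by oxygen functions, which invites aryltetralin or tetrahydrofuran formation. Hydrogenolytic removal competes with the O-benzyl groups.
- In exchange the chosen route has C7' and C7'' as CH2 from the start and builds each arene around that sp3 carbon, so no aryl organometallic and no benzylic deoxygenation is needed.

Key step: step 8

Assumption: step 10 is expected to give a set of partly O-methylated pyrogallol ethers; the route is written for the least methylated member (one free phenol per ring, 21), because every member of the set gives 22 in step 11.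

## Route

Step 1
Reactants: 1 (S)-4-benzyl-1,3-oxazolidin-2-one; 2 pent-4-enoyl chloride
Product: 3 (S)-4-benzyl-3-(pent-4-enoyl)-1,3-oxazolidin-2-one
Conditions: Et3N, DMAP (cat.), CH2Cl2, 0 °C to rt
Reagents that add atoms: none
Why: N-Acylation of the oxazolidinone by the acid chloride under nucleophilic (DMAP) catalysis; the auxiliary stereocentre is not involved and no strong base is needed.

Step 2
Reactants: 3 (S)-4-benzyl-3-(pent-4-enoyl)-1,3-oxazolidin-2-one (two molecules)
Product: 5 (2R,3R)-2,3-diallyl-1,4-bis[(S)-4-benzyl-2-oxo-1,3-oxazolidin-3-yl]butane-1,4-dione, via lithium Z-enolate 4 (not isolated)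
Conditions: LiN(iPr)2, THF, -78 °C; then TiCl4, -78 °C to rt
Reagents that add atoms: none
Why: Oxidative homocoupling of a 3-acyl-2-oxazolidinone enolate: the chelated Z-enolate 4 is transmetalated by TiCl4, single-electron transfer to tetravalent titanium (which ends as trivalent titanium) gives α-carbonyl radicals, and these pair at their α carbons to form the C2–C3 bond. Each new centre should form on the enolate face away from the benzyl group of the (S)-auxiliary, the same sense as in alkylations of this enolate, which corresponds to R at both carbons; the R,S and S,S dimers are diastereomers of 5 and can be removed here by crystallisation or chromatography. The vinyl groups are too close to the radical centre to cyclise (only three- or four-membered rings could form).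

Step 3
Reactants: 5 (2R,3R)-2,3-diallyl-1,4-bis[(S)-4-benzyl-2-oxo-1,3-oxazolidin-3-yl]butane-1,4-dione
Product: 6 (2R,3R)-2,3-diallylbutane-1,4-diol
Conditions: LiBH4, MeOH (2 equiv), THF, 0 °C to rt
Reagents that add atoms: none
Why: Reductive cleavage of N-acyl oxazolidinones by LiBH4 at the exocyclic carbonyl; no enolate forms, so C2 and C3 keep their configuration, and neither centre is next to a carbonyl again until the last step. Auxiliary 1 is recovered.

Step 4
Reactants: 6 (2R,3R)-2,3-diallylbutane-1,4-diol
Product: 7 (4R,5R)-4,5-bis[(benzyloxy)methyl]octa-1,7-diene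
Conditions: NaH, BnBr, Bu4NI (cat.), THF/DMF, 0 °C to rt
Reagents that add atoms: benzyl bromide, BrCc1ccccc1
Why: Williamson ether synthesis; benzyl ethers are chosen because they withstand alkoxide, hot aqueous hydroxide, warm mineral acid and HI in methanol, all of which lie ahead, whereas silyl ethers would be lost in the last two.

Step 5
Reactants: 7 (4R,5R)-4,5-bis[(benzyloxy)methyl]octa-1,7-diene
Product: 9 (3R,4R)-3,4-bis[(benzyloxy)methyl]hexanedial, via bis(ozonide) 8 (not isolated)
Conditions: O3, CH2Cl2, -78 °C; then PPh3, -78 °C to rt
Reagents that add atoms: ozone, [O-][O+]=O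
Why: Ozonolysis of the two terminal alkenes with reductive work-up; each vinyl group gives the aldehyde and formaldehyde. Ozone is stopped at the first blue colour so that the benzyl ethers are not oxidised, and 9, a 1,6-dialdehyde prone to intramolecular aldol condensation, is used at once without chromatography.

Step 6
Reactants: 10 methyltriphenylphosphonium bromide (2 equiv); 11 methoxyacetyl chloride
Product: 14 1-methoxy-3-(triphenyl-λ5-phosphanylidene)propan-2-one, via methylenetriphenylphosphorane 12 (not isolated), via acylphosphonium chloride 13 (not isolated)
Conditions: n-BuLi, THF, 0 °C; then 11 (0.5 equiv), -78 °C to rt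
Reagents that add atoms: none
Why: C-Acylation of a phosphorus ylide with transylidation: 12 attacks the acid chloride to give phosphonium salt 13, whose acidified CH2 is deprotonated by the second equivalent of 12 to leave the stable keto ylide 14.

Step 7
Reactants: 9 (3R,4R)-3,4-bis[(benzyloxy)methyl]hexanedial; 14 1-methoxy-3-(triphenyl-λ5-phosphanylidene)propan-2-one (2.5 equiv)
Product: 15 (3E,6R,7R,9E)-6,7-bis[(benzyloxy)methyl]-1,12-dimethoxydodeca-3,9-diene-2,11-dione
Conditions: CH2Cl2, 40 °C
Reagents that add atoms: none
Why: Twofold Wittig olefination with a carbonyl-stabilised ylide, which should give the E-enones; the neutral conditions keep the 1,6-dialdehyde from self-condensing, and because no metathesis is involved the ring closure of the 1,7-diene 7 to a cyclohexene never arises.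

Step 8
Reactants: 15 (3E,6R,7R,9E)-6,7-bis[(benzyloxy)methyl]-1,12-dimethoxydodeca-3,9-diene-2,11-dione; 16 dimethyl malonate (3 equiv)
Product: 18 dimethyl 6,6'-[(2R,3R)-2,3-bis[(benzyloxy)methyl]butane-1,4-diyl]bis(3-methoxy-2,4-dioxocyclohexane-1-carboxylate), via bis-Michael adduct 17 (not isolated)
Conditions: NaOMe (3 equiv), MeOH, 0 °C to rt, then reflux, under Ar; AcOH
Reagents that add atoms: none
Why: This is a Michael–Claisen annulation, the reaction type by which an enone and a malonate are condensed to a cyclohexane-1,3-dione (as in the preparation of 5-alkylcyclohexane-1,3-diones from alk-3-en-2-ones). The sodium enolate of 16 (NaCH(CO2Me)2) adds to the β carbon of each enone of 15 to give 17; proton transfer then forms the ketone enolate on the methoxy-bearing side, which attacks one malonate ester carbonyl and expels methoxide. Each of the two rings closes by 6-exo-trig attack of this carbanion on the ester carbonyl (Dieckmann-type Claisen condensation); the other enolate of the same ketone could only close a four-membered ring. Closure is driven to completion because 18 is at once deprotonated to a doubly stabilised dione enolate, which is why a full equivalent of NaOMe per ring is used. New stereocentres arise at three carbons of each ring, but none is controlled and none is needed, since all are erased on aromatisation; C2 and C3 of the core are separated from every carbonyl by a CH2 group and cannot be epimerised by the alkoxide. The selectivity required is chemoselectivity: intermolecular addition of 16 to both enones must precede Claisen closure and must outrun addition of a carbanion of one arm to the enone of the other, which would close seven-membered rings. This is secured by adding 15 to an excess of the preformed malonate enolate at 0 °C, by the enone being the only Michael acceptor present, and by the six-membered ring being the only unstrained closure open to each adduct.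

Step 9
Reactants: 18 dimethyl 6,6'-[(2R,3R)-2,3-bis[(benzyloxy)methyl]butane-1,4-diyl]bis(3-methoxy-2,4-dioxocyclohexane-1-carboxylate)
Product: 20 5,5'-[(2R,3R)-2,3-bis[(benzyloxy)methyl]butane-1,4-diyl]bis(2-methoxycyclohexane-1,3-dione), via dicarboxylic acid 19 (not isolated)
Conditions: NaOH, H2O/MeOH, reflux, under Ar; then HCl to pH 2, 70 °C
Reagents that add atoms: none
Why: Ester saponification followed by decarboxylation of the β-keto acids 19 on acidification and warming, the standard finish of a malonate-based dione synthesis; during the basic stage each ring is a delocalised dione enolate, which protects it from retro-Claisen cleavage, and air is excluded because this enolate is electron-rich.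

Step 10
Reactants: 20 5,5'-[(2R,3R)-2,3-bis[(benzyloxy)methyl]butane-1,4-diyl]bis(2-methoxycyclohexane-1,3-dione)
Product: 21 5,5'-[(2R,3R)-2,3-bis[(benzyloxy)methyl]butane-1,4-diyl]bis(2,3-dimethoxyphenol)
Conditions: I2 (2.2 equiv), MeOH, reflux
Reagents that add atoms: methanol, CO
Why: Oxidative aromatisation of cyclohexane-1,3-diones with I2 in methanol: HI from the first turnover catalyses conversion of the dione into its methyl enol ether, iodination at a flanking CH2 and loss of HI give a cyclohexadienone, and this tautomerises to the phenol, a net two-electron oxidation per ring. The methoxy group between the carbonyls blocks that position, so productive halogenation can only occur at the ring CH2 groups; all ring stereocentres vanish here.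

Step 11
Reactants: 21 5,5'-[(2R,3R)-2,3-bis[(benzyloxy)methyl]butane-1,4-diyl]bis(2,3-dimethoxyphenol)
Product: 22 (2R,3R)-1,4-bis(benzyloxy)-2,3-bis(3,4,5-trimethoxybenzyl)butane
Conditions: Me2SO4, K2CO3, acetone, reflux
Reagents that add atoms: dimethyl sulfate, COS(=O)(=O)OC
Why: Williamson O-methylation of the phenols; more highly methylated material from step 10 is left unchanged or completed, so everything converges on 22.

Step 12
Reactants: 22 (2R,3R)-1,4-bis(benzyloxy)-2,3-bis(3,4,5-trimethoxybenzyl)butane
Product: 23 (2R,3R)-2,3-bis(3,4,5-trimethoxybenzyl)butane-1,4-diol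
Conditions: H2 (1 atm), Pd/C, EtOAc/MeOH, rt
Reagents that add atoms: none
Why: Catalytic hydrogenolysis of the two primary benzyl ethers; the new arenes carry no benzylic heteroatom, so their CH2–aryl bonds are not cleaved.

Step 13
Reactants: 23 (2R,3R)-2,3-bis(3,4,5-trimethoxybenzyl)butane-1,4-diol
Product: 26 (3R,4R)-3,4-bis(3,4,5-trimethoxybenzyl)dihydrofuran-2(3H)-one, (-)-cubebininolide, via hydroxy aldehyde 24 (not isolated), via lactol 25 (not isolated)
Conditions: TEMPO (cat.), PhI(OAc)2, CH2Cl2, rt
Reagents that add atoms: none
Why: Oxoammonium-mediated oxidative lactonisation of a 1,4-diol: one primary alcohol is oxidised to aldehyde 24, which is trapped by the other hydroxyl as the five-membered lactol 25, and this is oxidised again to the lactone. Because 23 is C2-symmetric both hydroxyls lead to the same product; the medium is only weakly acidic (AcOH), so the centre that becomes C2 should not epimerise, and trans is in any case the more stable arrangement.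

## Compound list

1 | (S)-4-benzyl-1,3-oxazolidin-2-one | O=C1OC[C@H](Cc2ccccc2)N1 | starting material
2 | pent-4-enoyl chloride | C=CCCC(=O)Cl | starting material
3 | (S)-4-benzyl-3-(pent-4-enoyl)-1,3-oxazolidin-2-one | C=CCCC(=O)N1C(=O)OC[C@@H]1Cc1ccccc1 | intermediate
4 | lithium (Z)-1-[(S)-4-benzyl-2-oxo-1,3-oxazolidin-3-yl]penta-1,4-dien-1-olate | [Li]O/C(=C\CC=C)N1C(=O)OC[C@@H]1Cc1ccccc1 | intermediate
5 | (2R,3R)-2,3-diallyl-1,4-bis[(S)-4-benzyl-2-oxo-1,3-oxazolidin-3-yl]butane-1,4-dione | C=CC[C@@H](C(=O)N1C(=O)OC[C@@H]1Cc1ccccc1)[C@@H](CC=C)C(=O)N1C(=O)OC[C@@H]1Cc1ccccc1 | intermediate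
6 | (2R,3R)-2,3-diallylbutane-1,4-diol | C=CC[C@@H](CO)[C@@H](CC=C)CO | intermediate
7 | (4R,5R)-4,5-bis[(benzyloxy)methyl]octa-1,7-diene | C=CC[C@@H](COCc1ccccc1)[C@@H](CC=C)COCc1ccccc1 | intermediate
8 | 3,3'-[(2R,3R)-2,3-bis[(benzyloxy)methyl]butane-1,4-diyl]bis(1,2,4-trioxolane), ozonide carbons unassigned | C1(C[C@@H](COCc2ccccc2)[C@@H](CC2OCOO2)COCc2ccccc2)OCOO1 | intermediate
9 | (3R,4R)-3,4-bis[(benzyloxy)methyl]hexanedial | O=CC[C@@H](COCc1ccccc1)[C@@H](CC=O)COCc1ccccc1 | intermediate
10 | methyltriphenylphosphonium bromide | C[P+](c1ccccc1)(c1ccccc1)c1ccccc1.[Br-] | starting material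
11 | methoxyacetyl chloride | COCC(=O)Cl | starting material
12 | methylenetriphenylphosphorane | C=P(c1ccccc1)(c1ccccc1)c1ccccc1 | intermediate
13 | (3-methoxy-2-oxopropyl)triphenylphosphonium chloride | COCC(=O)C[P+](c1ccccc1)(c1ccccc1)c1ccccc1.[Cl-] | intermediate
14 | 1-methoxy-3-(triphenyl-λ5-phosphanylidene)propan-2-one | COCC(=O)C=P(c1ccccc1)(c1ccccc1)c1ccccc1 | intermediate
15 | (3E,6R,7R,9E)-6,7-bis[(benzyloxy)methyl]-1,12-dimethoxydodeca-3,9-diene-2,11-dione | COCC(=O)/C=C/C[C@H]([C@H](COCc1ccccc1)C/C=C/C(=O)COC)COCc1ccccc1 | intermediate
16 | dimethyl malonate | COC(=O)CC(=O)OC | starting material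
17 | tetramethyl 2,2'-[(6R,7R)-6,7-bis[(benzyloxy)methyl]-1,12-dimethoxy-2,11-dioxododecane-4,9-diyl]dimalonate, C4 and C9 unassigned | COCC(=O)CC(C[C@H]([C@H](COCc1ccccc1)CC(CC(=O)COC)C(C(=O)OC)C(=O)OC)COCc1ccccc1)C(C(=O)OC)C(=O)OC | intermediate
18 | dimethyl 6,6'-[(2R,3R)-2,3-bis[(benzyloxy)methyl]butane-1,4-diyl]bis(3-methoxy-2,4-dioxocyclohexane-1-carboxylate), ring centres unassigned | COC(=O)C1C(C[C@H]([C@H](COCc2ccccc2)CC2CC(=O)C(OC)C(=O)C2C(=O)OC)COCc2ccccc2)CC(=O)C(OC)C1=O | intermediate
19 | 6,6'-[(2R,3R)-2,3-bis[(benzyloxy)methyl]butane-1,4-diyl]bis(3-methoxy-2,4-dioxocyclohexane-1-carboxylic acid), ring centres unassigned | OC(=O)C1C(C[C@H]([C@H](COCc2ccccc2)CC2CC(=O)C(OC)C(=O)C2C(=O)O)COCc2ccccc2)CC(=O)C(OC)C1=O | intermediate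
20 | 5,5'-[(2R,3R)-2,3-bis[(benzyloxy)methyl]butane-1,4-diyl]bis(2-methoxycyclohexane-1,3-dione) | COC1C(=O)CC(C[C@H]([C@H](COCc2ccccc2)CC2CC(=O)C(OC)C(=O)C2)COCc2ccccc2)CC1=O | intermediate
21 | 5,5'-[(2R,3R)-2,3-bis[(benzyloxy)methyl]butane-1,4-diyl]bis(2,3-dimethoxyphenol) | COc1cc(C[C@H]([C@H](COCc2ccccc2)Cc2cc(O)c(OC)c(OC)c2)COCc2ccccc2)cc(O)c1OC | intermediate
22 | (2R,3R)-1,4-bis(benzyloxy)-2,3-bis(3,4,5-trimethoxybenzyl)butane | COc1cc(C[C@H]([C@H](COCc2ccccc2)Cc2cc(OC)c(OC)c(OC)c2)COCc2ccccc2)cc(OC)c1OC | intermediate
23 | (2R,3R)-2,3-bis(3,4,5-trimethoxybenzyl)butane-1,4-diol | COc1cc(C[C@H]([C@H](CO)Cc2cc(OC)c(OC)c(OC)c2)CO)cc(OC)c1OC | intermediate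
24 | (2R,3R)-3-(hydroxymethyl)-2-(3,4,5-trimethoxybenzyl)-4-(3,4,5-trimethoxyphenyl)butanal | COc1cc(C[C@H]([C@H](C=O)Cc2cc(OC)c(OC)c(OC)c2)CO)cc(OC)c1OC | intermediate
25 | (3R,4R)-3,4-bis(3,4,5-trimethoxybenzyl)tetrahydrofuran-2-ol, C2 unassigned | COc1cc(C[C@H]2COC(O)[C@@H]2Cc2cc(OC)c(OC)c(OC)c2)cc(OC)c1OC | intermediate
26 | (3R,4R)-3,4-bis(3,4,5-trimethoxybenzyl)dihydrofuran-2(3H)-one, (-)-cubebininolide | COc1cc(C[C@H]2COC(=O)[C@@H]2Cc2cc(OC)c(OC)c(OC)c2)cc(OC)c1OC | target

## Step count and least certain steps

Total: 13 steps. Longest linear sequence: 12 steps (steps 1 to 5 and 7 to 13, from 1 and 2); step 6 is a one-step side branch.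

Step 8 (key step). The most likely failure is cross-reaction between the two arms: the malonate carbanion of a mono-adduct, or a dienolate formed by γ-deprotonation of one enone, adding to the enone on the neighbouring carbon. The reaction may also stall at 17 if enolisation toward the methoxy-bearing carbon is slow, with retro-Michael loss on heating. The fallback inverts the roles of the two components while keeping the same ring construction. It sets out from dialdehyde 9, which is condensed with methyl (triphenylphosphoranylidene)acetate (CH2Cl2, rt) to dimethyl (2E,5R,6R,8E)-5,6-bis[(benzyloxy)methyl]deca-2,8-dienedioate F1. F1 is then heated with methyl 4-methoxy-3-oxobutanoate and NaOMe in MeOH. The β-keto ester adds through its C2 to each enoate and its methoxy-bearing C4 closes onto the enoate ester, which gives the same bis(dione ester) 18, where the fallback rejoins the route. The enoate is less electrophilic and less γ-acidic than the enone, which disfavours cross-arm additions, and the classical condensation of crotonates with acetoacetates to 5-substituted cyclohexane-1,3-diones is the model.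

Step 10. Iodination may occur at the methoxy-bearing enol carbon instead of the flanking CH2 (unproductive), dehydrogenation may stop short, or the electron-rich phenolic products may be iodinated on the ring; the HI formed may also erode ether groups on long heating. The fallback replaces halogenation by a palladium-mediated dehydrogenation. It sets out from 20, which is converted with HC(OMe)3, MeOH and TsOH (cat.) into the bis(vinylogous ester) 5,5'-[(2R,3R)-2,3-bis[(benzyloxy)methyl]butane-1,4-diyl]bis(2,3-dimethoxycyclohex-2-en-1-one) F2. Kinetic deprotonation at the CH2 next to the carbonyl (LiN(iPr)2, THF, -78 °C) and silylation with Me3SiCl give the bis(trimethylsilyl dienol ether) F3. Saegusa–Ito oxidation of F3 with Pd(OAc)2 in MeCN, in which divalent palladium is reduced to zerovalent palladium, gives the cyclohexadienones, which tautomerise to bis(phenol) 21, where the route is rejoined.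

Step 2. Facial selectivity in the radical pairing may be poor, or the titanium enolate may be reduced back to 3 instead of coupling, because the outcome depends on the lifetime and aggregation of the titanium-bound radical. The fallback builds the two centres one after the other by enolate alkylations. It sets out from 3: deprotonation with NaN(SiMe3)2 (THF, -78 °C) and alkylation with tert-butyl bromoacetate, anti to the benzyl group, should give tert-butyl (R)-3-[(S)-4-benzyl-2-oxo-1,3-oxazolidine-3-carbonyl]hex-5-enoate F4. LiBH4 removes the auxiliary and gives tert-butyl (R)-3-(hydroxymethyl)hex-5-enoate F5, and CF3CO2H in CH2Cl2 closes it to (R)-4-allyldihydrofuran-2(3H)-one F6. Alkylation of the lactone enolate (LiN(iPr)2, THF, -78 °C; allyl bromide) takes place trans to the β substituent and gives (3R,4R)-3,4-diallyldihydrofuran-2(3H)-one F7. LiAlH4 reduces F7 to diol 6, where the route is rejoined.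

Step 13. The second alcohol may be oxidised before the lactol closes (giving a dialdehyde), the aldehyde α carbon may epimerise, or the trivalent iodine oxidant may attack the electron-rich arenes. The fallback separates oxidation from lactone formation. It sets out from 23, which is oxidised fully (TEMPO (cat.), NaClO2, NaOCl (cat.), phosphate buffer, MeCN) to (2R,3R)-2,3-bis(3,4,5-trimethoxybenzyl)succinic acid F8. Ac2O closes F8 to the trans anhydride (3R,4R)-3,4-bis(3,4,5-trimethoxybenzyl)dihydrofuran-2,5-dione F9. NaBH4 in THF reduces one carbonyl of F9 (both are equivalent by symmetry), and acidic work-up lactonises the hydroxy acid to 26.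

## Further compounds

F1 | step 8 | dimethyl (2E,5R,6R,8E)-5,6-bis[(benzyloxy)methyl]deca-2,8-dienedioate | COC(=O)/C=C/C[C@H]([C@H](COCc1ccccc1)C/C=C/C(=O)OC)COCc1ccccc1
F2 | step 10 | 5,5'-[(2R,3R)-2,3-bis[(benzyloxy)methyl]butane-1,4-diyl]bis(2,3-dimethoxycyclohex-2-en-1-one) | COC1=C(OC)C(=O)CC(C[C@H]([C@H](COCc2ccccc2)CC2CC(OC)=C(OC)C(=O)C2)COCc2ccccc2)C1
F3 | step 10 | bis(trimethylsilyl dienol ether) of F2, 1-trimethylsilyloxy-2,3-dimethoxycyclohexa-1,3-dien-5-yl rings | COC1=C(OC)C(O[Si](C)(C)C)=CC(C[C@H]([C@H](COCc2ccccc2)CC2C=C(O[Si](C)(C)C)C(OC)=C(OC)C2)COCc2ccccc2)C1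
F4 | step 2 | tert-butyl (R)-3-[(S)-4-benzyl-2-oxo-1,3-oxazolidine-3-carbonyl]hex-5-enoate | C=CC[C@H](CC(=O)OC(C)(C)C)C(=O)N1C(=O)OC[C@@H]1Cc1ccccc1
F5 | step 2 | tert-butyl (R)-3-(hydroxymethyl)hex-5-enoate | C=CC[C@H](CC(=O)OC(C)(C)C)CO
F6 | step 2 | (R)-4-allyldihydrofuran-2(3H)-one | C=CC[C@H]1COC(=O)C1
F7 | step 2 | (3R,4R)-3,4-diallyldihydrofuran-2(3H)-one | C=CC[C@H]1COC(=O)[C@@H]1CC=C
F8 | step 13 | (2R,3R)-2,3-bis(3,4,5-trimethoxybenzyl)succinic acid | COc1cc(C[C@H]([C@H](C(=O)O)Cc2cc(OC)c(OC)c(OC)c2)C(=O)O)cc(OC)c1OC
F9 | step 13 | (3R,4R)-3,4-bis(3,4,5-trimethoxybenzyl)dihydrofuran-2,5-dione | COc1cc(C[C@H]2C(=O)OC(=O)[C@@H]2Cc2cc(OC)c(OC)c(OC)c2)cc(OC)c1OC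
A1 | alternative 1 | (2R,3R)-2,3-dimethyl-N1,N4-di(quinolin-8-yl)succinamide | C[C@H]([C@H](C(=O)Nc1cccc2cccnc12)C)C(=O)Nc1cccc2cccnc12
A2 | alternative 1 | 5-iodo-1,2,3-trimethoxybenzene | COc1cc(I)cc(OC)c1OC
A3 | alternative 1 | palladium diacetate | CC(=O)[O-].CC(=O)[O-].[Pd+2]
A4 | alternative 1 | silver acetate | CC(=O)[O-].[Ag+]
A5 | alternative 1 | (2R,3R)-N1,N4-di(quinolin-8-yl)-2,3-bis(3,4,5-trimethoxybenzyl)succinamide | COc1cc(C[C@H]([C@H](C(=O)Nc2cccc3cccnc23)Cc2cc(OC)c(OC)c(OC)c2)C(=O)Nc2cccc3cccnc23)cc(OC)c1OC
A6 | alternative 2 | (R)-2-(3,4,5-trimethoxybenzyl)-4-oxo-4-(3,4,5-trimethoxyphenyl)butanoic acid | COc1cc(C[C@H](CC(=O)c2cc(OC)c(OC)c(OC)c2)C(=O)O)cc(OC)c1OC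
A7 | alternative 2 | formaldehyde | C=O
A8 | alternative 2 | (3R,4R)-3-(3,4,5-trimethoxybenzyl)-4-(3,4,5-trimethoxybenzoyl)dihydrofuran-2(3H)-one | COc1cc(C(=O)[C@H]2COC(=O)[C@@H]2Cc2cc(OC)c(OC)c(OC)c2)cc(OC)c1OC
A9 | alternative 3 | buta-1,3-diene | C=CC=C
A10 | alternative 3 | bis[(1S,2R,5S)-2-isopropyl-5-methylcyclohexyl] fumarate | O=C(/C=C/C(=O)O[C@H]1C[C@@H](C)CC[C@@H]1C(C)C)O[C@H]1C[C@@H](C)CC[C@@H]1C(C)C
A11 | alternative 3 | diethylaluminium chloride | CC[Al](Cl)CC
A12 | alternative 3 | bis[(1S,2R,5S)-2-isopropyl-5-methylcyclohexyl] (1R,2R)-cyclohex-4-ene-1,2-dicarboxylate | C1[C@H]([C@H](C(=O)O[C@H]2C[C@@H](C)CC[C@@H]2C(C)C)CC=C1)C(=O)O[C@H]1C[C@@H](C)CC[C@@H]1C(C)C
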